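## Retrosynthetic overview

1. The α-methylene-γ-lactone is closed last by Pd-cyclocarbonylation of a C7-ethynyl / C8-OH pair; the C9 angelate and the C9/C10 diol come from an (E)-C9=C10 olefin.
2. The ten-membered ring, with C6–O, C7 and C8, comes from a tandem anionic oxy-Cope / enolate oxygenation of a trans-1,2-dialkenylcyclohexanol (C5–C10 broken, C7–C8 formed).
3. That cyclohexanol comes from alkoxide-directed conjugate alkenylation (C10) and ketone reduction (C2) of a 4-hydroxycyclohexenone.
4. The enone comes from catalytic enantioselective desymmetrization of an achiral p-quinol, made by oxidative dearomatization of 2,6-dimethylphenol and diynide addition.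
5. Ring order: six-membered carbocycle (from the arene), then ten-membered carbocycle (ring expansion), then γ-lactone.

Assumption: ring atoms are numbered as in the target (C1 CH2, C2 CHOH, C3 CH2, C4 CHMe, C5 C=O, C6 CH–O-isobutyryl, C7, C8 lactone CH–O, C9 CH–O-angeloyl, C10 C(OH)Me). The target SMILES is then (2S,4S,6S,7R,8R,9S,10S).
Assumption: tert-butoxyacetylene (6) is purchased; if not, it is two steps from KOtBu and trichloroethylene.

## Route

Step 1
Reactants: 1, 2,6-dimethylphenol
Product: 2, 4,4-dimethoxy-2,6-dimethylcyclohexa-2,5-dien-1-one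
Conditions: PhI(OAc)2 (2.2 equiv), MeOH, 0 °C to rt
Reagents that add atoms: methanol, CO
Why: Hypervalent-iodine oxidative dearomatization (para-methoxylation, then a second oxidation to the quinone monoketal) gives the mirror-symmetric dienone in which the only carbonyl is flanked by the two methyl-bearing carbons; no stereocentre is formed.

Step 2
Reactants: 2; 3, 1,4-bis(trimethylsilyl)buta-1,3-diyne
Product: 4, 4-hydroxy-3,5-dimethyl-4-[(1E)-4-(trimethylsilyl)but-1-en-3-yn-1-yl]cyclohexa-2,5-dien-1-one (achiral)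
Conditions: 3, MeLi·LiBr, THF, 0 °C to rt; add 2, −78 °C; then Red-Al, −78 to 0 °C; then 1 M aq. HCl/THF, 0 °C
Reagents that add atoms: water, O (new carbonyl oxygen on ketal hydrolysis); the C4 unit comes from reactant 3
Why: Acetylide 1,2-addition to the only carbonyl, propargylic-alkoxide-directed trans-hydroalumination of the proximal alkyne only (E-enyne), and mild hydrolysis of the bis-allylic ketal give the p-quinol, which keeps a mirror plane through C2 and C5.

Step 3 (key step)
Reactants: 4
Product: 5, (4S,5S)-4-hydroxy-3,5-dimethyl-4-[(1E)-4-(trimethylsilyl)but-1-en-3-yn-1-yl]cyclohex-2-en-1-one (cyclohexenone numbering; target C5 = S, C4 = S)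
Conditions: Cu(OAc)2 (5 mol%), (R)-DTBM-SEGPHOS (5.5 mol%; use the antipode if induction is opposite), (EtO)2MeSiH (2.5 equiv), toluene, −40 °C; then 1 M aq. HCl/THF
Reagents that add atoms: none
Why: Proposed new method: a chiral-bisphosphine CuH conjugate reduction should select one of the two enantiotopic β-methyl enone arms and deliver hydride to the dienone face syn to the C5 oxygen (the usual facial preference of 4-oxy-4-carbon dienones), which sets C4 (Me trans to OH) and makes C5 stereogenic; the silyl dienol ether formed is no longer an enone, so the second arm is spared, and the enyne is far less electrophilic; closest known reactions are the CuH/DTBM-SEGPHOS desymmetrization of 4,4-disubstituted cyclohexadienones and asymmetric CuH reduction of 3-methylcyclohexenones.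

Step 4
Reactants: 6, tert-butoxyacetylene
Product: 7, (E)-1-tert-butoxy-2-iodoethene
Conditions: Cp2Zr(H)Cl, THF, rt; then I2, 0 °C
Reagents that add atoms: iodine, II
Why: Schwartz syn-hydrozirconation puts Zr on the terminal carbon and iodinolysis with retention gives the (E)-β-alkoxyvinyl iodide.

Step 5
Reactants: 5; 7
Product: 8, (3R,4S,5S)-3-[(E)-2-tert-butoxyethenyl]-4-hydroxy-3,5-dimethyl-4-[(1E)-4-(trimethylsilyl)but-1-en-3-yn-1-yl]cyclohexan-1-one
Conditions: 7 (3.5 equiv), t-BuLi, Et2O, −78 °C; MgBr2·OEt2; then 5, THF/DMPU, −78 to −20 °C; aq. NH4Cl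
Reagents that add atoms: none (the alkenyl group comes from reactant 7)
Why: Alkoxide-directed (ligand-assisted) conjugate addition: the C5 magnesium alkoxide binds the alkenyl-magnesium and delivers it to the adjacent β-carbon, so the C10 quaternary centre forms with the alkenyl group syn to the C5 oxygen and trans to the enynyl group.

Step 6
Reactants: 8
Product: 9, (1S,2R,4S,6S)-2-[(E)-2-tert-butoxyethenyl]-2,6-dimethyl-1-[(1E)-4-(trimethylsilyl)but-1-en-3-yn-1-yl]cyclohexane-1,4-diol
Conditions: L-Selectride, THF, −78 °C; H2O2, pH 7 buffer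
Reagents that add atoms: none
Why: In the preferred chair (both alkenyl groups axial, both methyls equatorial) the axial C10 alkenyl group blocks axial attack at C2, so the bulky hydride attacks equatorially and gives the axial alcohol, cis to the C5-OH (as with 3,3,5-trimethylcyclohexanone).

Step 7
Reactants: 9
Product: 10, (1S,2R,4S,6S)-2-[(E)-2-tert-butoxyethenyl]-4-[(tert-butyldimethylsilyl)oxy]-2,6-dimethyl-1-[(1E)-4-(trimethylsilyl)but-1-en-3-yn-1-yl]cyclohexan-1-ol
Conditions: TBSOTf (1.05 equiv), 2,6-lutidine, CH2Cl2, −78 °C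
Reagents that add atoms: TBSOTf, CC(C)(C)[Si](C)(C)OS(=O)(=O)C(F)(F)F
Why: Selective silylation of the secondary alcohol; the tertiary alcohol between two fully substituted carbons does not react at −78 °C, and lutidine protects the enol ether.

Step 8
Reactants: 10
Product: 11, (2S,4S,6S,7R,8S,9E)-8-tert-butoxy-2-[(tert-butyldimethylsilyl)oxy]-4,10-dimethyl-5-oxo-7-[(trimethylsilyl)ethynyl]cyclodec-9-en-6-yl 2-methylpropanoate (target numbering; C8 is S here only because CIP priorities change)
Conditions: KHMDS (1.1 equiv), 18-crown-6, THF, −78 to 23 °C; then −78 °C, trans-2-(phenylsulfonyl)-3-phenyloxaziridine; then i-PrCOCl, −78 to 0 °C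
Reagents that add atoms: Davis oxaziridine, O=S(=O)(N1OC1c1ccccc1)c1ccccc1 (adds O); isobutyryl chloride, CC(C)C(Cl)=O
Why: Anionic oxy-Cope rearrangement of the trans-dialkenyl alkoxide through the chair transition state with both (E)-alkenyl termini equatorial forms C7–C8 with the two substituents trans, the (E)-C9=C10 olefin and the C5–C6 enolate regiospecifically (the C5/C10 chirality is relayed to C7/C8); Davis hydroxylation on the peripheral enolate face, opposite the transannular olefin, gives 6S, and the alkoxide is acylated in situ.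

Step 9
Reactants: 11
Product: 12, (2S,4S,6S,7R,8R,9S,10S)-8-tert-butoxy-2-[(tert-butyldimethylsilyl)oxy]-7-ethynyl-9,10-dihydroxy-4,10-dimethyl-5-oxocyclodecan-6-yl 2-methylpropanoate
Conditions: OsO4 (5 mol%), NMO, acetone/H2O, 0 °C to rt; then KF, MeOH, rt
Reagents that add atoms: osmium tetroxide, O=[Os](=O)(=O)=O; NMO, C[N+]1([O-])CCOCC1; water, O
Why: Upjohn syn-dihydroxylation of the only olefin from its outer face (the inner face is blocked by the ring, and C8–H rather than C8–OtBu lies on the attacked face) gives the 9S,10S diol required by syn addition to the E-olefin; KF/MeOH then removes only the alkynyl TMS group.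

Step 10
Reactants: 12; 13, angelic acid
Product: 14, (2S,4S,6S,7R,8R,9S,10S)-8-tert-butoxy-2-[(tert-butyldimethylsilyl)oxy]-7-ethynyl-10-hydroxy-4,10-dimethyl-6-(2-methylpropanoyloxy)-5-oxocyclodecan-9-yl (Z)-2-methylbut-2-enoate
Conditions: 13, 2,4,6-trichlorobenzoyl chloride, Et3N, toluene, rt; then 12, 75 °C (no DMAP)
Reagents that add atoms: none (the acyl group comes from reactant 13)
Why: Yamaguchi mixed-anhydride esterification of the only acylable hydroxyl (C9-OH; C10-OH is tertiary), run without DMAP to avoid angelate-to-tiglate isomerization.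

Step 11
Reactants: 14
Product: 15, (2S,4S,6S,7R,8R,9S,10S)-7-ethynyl-2,8,10-trihydroxy-4,10-dimethyl-6-(2-methylpropanoyloxy)-5-oxocyclodecan-9-yl (Z)-2-methylbut-2-enoate
Conditions: TFA/CH2Cl2 (1:3), H2O (5 equiv), 0 °C to rt
Reagents that add atoms: none
Why: Acidolysis removes the tert-butyl ether (as isobutene) and the TBS ether in one operation; the esters, the tertiary alcohol and the alkyne tolerate cold TFA.

Step 12
Reactants: 15
Product: 16, target
Conditions: PdCl2 (5 mol%), PPh3 (10 mol%), SnCl2 (5 mol%), CO (7 atm), MeCN, 60 °C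
Reagents that add atoms: carbon monoxide, [C-]#[O+]
Why: Norton-type Pd-catalysed cyclocarbonylation of the homopropargylic alcohol: the C8 alkoxycarbonyl-palladium adds cis across the alkyne to close the five-membered ring and protonolysis gives the exo-methylene, forming the trans-fused α-methylene-γ-lactone without touching any stereocentre.

## Compound list

1 | 2,6-dimethylphenol | Cc1cccc(C)c1O | starting material
2 | 4,4-dimethoxy-2,6-dimethylcyclohexa-2,5-dien-1-one | COC1(OC)C=C(C)C(=O)C(C)=C1 | intermediate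
3 | 1,4-bis(trimethylsilyl)buta-1,3-diyne | C[Si](C)(C)C#CC#C[Si](C)(C)C | starting material
4 | 4-hydroxy-3,5-dimethyl-4-[(1E)-4-(trimethylsilyl)but-1-en-3-yn-1-yl]cyclohexa-2,5-dien-1-one | CC1=CC(=O)C=C(C)C1(O)/C=C/C#C[Si](C)(C)C | intermediate
5 | (4S,5S)-4-hydroxy-3,5-dimethyl-4-[(1E)-4-(trimethylsilyl)but-1-en-3-yn-1-yl]cyclohex-2-en-1-one | O[C@]1(/C=C/C#C[Si](C)(C)C)[C@@H](C)CC(=O)C=C1C | intermediate
6 | tert-butoxyacetylene | CC(C)(C)OC#C | starting material
7 | (E)-1-tert-butoxy-2-iodoethene | CC(C)(C)O/C=C/I | intermediate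
8 | (3R,4S,5S)-3-[(E)-2-tert-butoxyethenyl]-4-hydroxy-3,5-dimethyl-4-[(1E)-4-(trimethylsilyl)but-1-en-3-yn-1-yl]cyclohexan-1-one | O[C@]1(/C=C/C#C[Si](C)(C)C)[C@@H](C)CC(=O)C[C@]1(C)/C=C/OC(C)(C)C | intermediate
9 | (1S,2R,4S,6S)-2-[(E)-2-tert-butoxyethenyl]-2,6-dimethyl-1-[(1E)-4-(trimethylsilyl)but-1-en-3-yn-1-yl]cyclohexane-1,4-diol | O[C@]1(/C=C/C#C[Si](C)(C)C)[C@@H](C)C[C@H](O)C[C@]1(C)/C=C/OC(C)(C)C | intermediate
10 | (1S,2R,4S,6S)-2-[(E)-2-tert-butoxyethenyl]-4-[(tert-butyldimethylsilyl)oxy]-2,6-dimethyl-1-[(1E)-4-(trimethylsilyl)but-1-en-3-yn-1-yl]cyclohexan-1-ol | O[C@]1(/C=C/C#C[Si](C)(C)C)[C@@H](C)C[C@H](O[Si](C)(C)C(C)(C)C)C[C@]1(C)/C=C/OC(C)(C)C | intermediate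
11 | (2S,4S,6S,7R,8S,9E)-8-tert-butoxy-2-[(tert-butyldimethylsilyl)oxy]-4,10-dimethyl-5-oxo-7-[(trimethylsilyl)ethynyl]cyclodec-9-en-6-yl 2-methylpropanoate (target numbering) | CC(C)(C)O[C@@H]1[C@@H](C#C[Si](C)(C)C)[C@H](OC(=O)C(C)C)C(=O)[C@@H](C)C[C@H](O[Si](C)(C)C(C)(C)C)C/C(C)=C/1 | intermediate
12 | (2S,4S,6S,7R,8R,9S,10S)-8-tert-butoxy-2-[(tert-butyldimethylsilyl)oxy]-7-ethynyl-9,10-dihydroxy-4,10-dimethyl-5-oxocyclodecan-6-yl 2-methylpropanoate (target numbering) | CC(C)(C)O[C@@H]1[C@@H](C#C)[C@H](OC(=O)C(C)C)C(=O)[C@@H](C)C[C@H](O[Si](C)(C)C(C)(C)C)C[C@](C)(O)[C@H]1O | intermediate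
13 | angelic acid, (Z)-2-methylbut-2-enoic acid | C/C=C(/C)C(=O)O | starting material
14 | C9 angelate of 12 (target numbering, 2S,4S,6S,7R,8R,9S,10S) | CC(C)(C)O[C@@H]1[C@@H](C#C)[C@H](OC(=O)C(C)C)C(=O)[C@@H](C)C[C@H](O[Si](C)(C)C(C)(C)C)C[C@](C)(O)[C@H]1OC(=O)/C(C)=C\C | intermediate
15 | (2S,4S,6S,7R,8R,9S,10S)-7-ethynyl-2,8,10-trihydroxy-4,10-dimethyl-6-(2-methylpropanoyloxy)-5-oxocyclodecan-9-yl (Z)-2-methylbut-2-enoate (target numbering) | O[C@@H]1[C@@H](C#C)[C@H](OC(=O)C(C)C)C(=O)[C@@H](C)C[C@H](O)C[C@](C)(O)[C@H]1OC(=O)/C(C)=C\C | intermediate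
16 | target | C=C1C(=O)O[C@@H]2[C@@H]1[C@H](OC(=O)C(C)C)C(=O)[C@@H](C)C[C@H](O)C[C@](C)(O)[C@H]2OC(=O)/C(C)=C\C | target

## Summary

Total step count: 12.
Longest linear sequence: 11 (steps 1–3 and 5–12 from 2,6-dimethylphenol; step 4 is a one-step branch).

Three steps most likely to fail:

- **Step 3 (CuH desymmetrization).** Risks are the face of hydride delivery relative to the C5 oxygen, ee on β-methyl enone arms, and competing enyne reduction. Fallback: give up catalyst control, run steps 3–6 racemically with an achiral copper hydride, and resolve secondary alcohol 9 by lipase-catalysed acylation (CAL-B, vinyl acetate).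
- **Step 5 (directed alkenylation).** Risks are forming a quaternary carbon next to the fully substituted carbinol, β-elimination of the β-alkoxyvinyl metal, and 1,2-addition. Fallback: build C10 before C5 by hydrogenating 2 to 4,4-dimethoxy-2,6-dimethylcyclohexanone, setting the quaternary centre by Pd-catalysed asymmetric α-alkenylation of its enolate with 7, then adding the enynyl-lithium to the C5 ketone, followed by ketal hydrolysis and C2 reduction.
- **Step 8 (oxy-Cope cascade).** Risks are the reactive chair, which places the C4 and C10 methyls 1,3-diaxial, survival of the alkynyl silane under alkoxide conditions, and face selectivity of the enolate oxidation. Fallback: a neutral stepwise sequence in which the tertiary OH is silylated, a thermal siloxy-Cope gives the isolable C5–C6 silyl enol ether, and Rubottom oxidation (DMDO) with separate isobutyrylation installs C6–O.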